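**Plan**

1. Retrosynthesis: with the four phenols masked as MOM ethers, ring C is cut at C4–C4a (acyl–aryl) and at O1–C8a. This leaves a ring-A aryne (C4a≡C8a) and an open β-silyloxy ester that holds ring B, C2, C3, C4 and O1.
2. Enabling feature: in ring A the acyl carbon C4 and the ether oxygen O1 sit on neighbouring carbons (C4a, C8a), and C4a is flanked by the C5 oxygen. This is the pattern left when an O-nucleophile and then a tethered acyl group add across a 3-alkoxyaryne; the C6 prenyl is para to C8a, so the aryne comes from a symmetrical phenol and no 8-prenyl isomer can form.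
3. Ring A piece (steps 1 to 6): resorcinol → bis-MOM ether → C2 prenylation → C–H borylation/oxidation para to prenyl → carbamate-directed ortho-silylation → silyl triflate 13.
4. Ring B piece (steps 7 to 11): 3-bromo-4,5-dihydroxybenzaldehyde → MOM ethers → Stille prenylation → Roskamp β-keto ester → asymmetric transfer hydrogenation → O–SiMe3 ether 19.
5. Forward order: rings A and B are made separately; ring C arises last in step 12 (O1–C8a, then ring closure by the C4–C4a bond); step 13 removes the MOM groups.
6. Stereochemistry: the only stereocentre, C2 (S), is set by the catalyst-controlled ketone reduction of step 10 and carried through untouched, since no bond to C2 is made or broken afterwards.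

Key step: step 12

Remark: atom numbers follow flavanone numbering (O1, C2, C3, C4, C4a, C5 to C8, C8a); prenyl = 3-methylbut-2-en-1-yl; MOM = methoxymethyl; TsDPEN = N-(4-toluenesulfonyl)-1,2-diphenylethane-1,2-diamine; Bpin = pinacolatoboryl.

**Route**

Step 1
Reactants: 1 resorcinol
Product: 2 1,3-bis(methoxymethoxy)benzene
Conditions: NaH (2.4 equiv), MOMCl (2.4 equiv), DMF, 0 °C to rt
Reagents that add atoms: chloromethyl methyl ether, COCCl
Why: Williamson-type O-alkylation of the bis-phenoxide by the reactive α-chloro ether should give the bis-acetal, whose MOM groups later serve as ortho-directing groups, as the aryne-polarising group and as the final protecting groups.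

Step 2
Reactants: 2 1,3-bis(methoxymethoxy)benzene
Product: 4 1,3-bis(methoxymethoxy)-2-(3-methylbut-2-en-1-yl)benzene, via [2,6-bis(methoxymethoxy)phenyl]lithium 3 (not isolated)
Conditions: n-BuLi (1.1 equiv), TMEDA, THF, 0 °C; prenyl bromide (1.2 equiv), −78 °C to rt
Reagents that add atoms: 1-bromo-3-methylbut-2-ene (prenyl bromide), CC(C)=CCBr
Why: Directed ortho-metalation should remove selectively the hydrogen between the two coordinating OMOM groups, and the aryllithium 3 is then alkylated at the primary carbon of the allylic bromide (SN2).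

Step 3
Reactants: 4 1,3-bis(methoxymethoxy)-2-(3-methylbut-2-en-1-yl)benzene
Product: 6 3,5-bis(methoxymethoxy)-4-(3-methylbut-2-en-1-yl)phenol, via arylboronic pinacol ester 5 (not isolated)
Conditions: B2pin2 (1.0 equiv), [Ir(OMe)(cod)]2 (1.5 mol%), 4,4'-di-tert-butyl-2,2'-bipyridine (3 mol%), THF, 70 °C; then 30% H2O2, aq NaOH, 0 °C to rt
Reagents that add atoms: bis(pinacolato)diboron, CC1(C)OB(OC1(C)C)B1OC(C)(C)C(C)(C)O1 (boryl group of 5); hydrogen peroxide, OO
Why: Iridium-catalysed aromatic C–H borylation is sterically controlled and should take the only ring CH that has no ortho substituent (para to prenyl, meta to both OMOM groups), and alkaline peroxide then converts C–B into C–O at the same carbon without epoxidising the trisubstituted alkene.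

Step 4
Reactants: 6 3,5-bis(methoxymethoxy)-4-(3-methylbut-2-en-1-yl)phenol
Product: 7 3,5-bis(methoxymethoxy)-4-(3-methylbut-2-en-1-yl)phenyl N-(propan-2-yl)carbamate
Conditions: i-PrNCO (1.5 equiv), Et3N (0.2 equiv), CH2Cl2, rt
Reagents that add atoms: isopropyl isocyanate, CC(C)N=C=O
Why: Base-catalysed addition of the phenol to the isocyanate (carbamoylation) should give the N-isopropyl carbamate, a strong ortho-directing group that can later be removed under mild base.

Step 5
Reactants: 7 3,5-bis(methoxymethoxy)-4-(3-methylbut-2-en-1-yl)phenyl N-(propan-2-yl)carbamate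
Product: 11 3,5-bis(methoxymethoxy)-4-(3-methylbut-2-en-1-yl)-2-(trimethylsilyl)phenyl N-(propan-2-yl)carbamate, via N-silyl carbamate 8 (not isolated), via ring-lithiated N-silyl carbamate 9 (not isolated), via N,C-bis(trimethylsilyl) carbamate 10 (not isolated)
Conditions: Me3SiOTf (1.1 equiv), TMEDA (1.1 equiv), Et2O, 0 °C to rt; n-BuLi (1.5 equiv), TMEDA (1.5 equiv), −78 °C; Me3SiCl (2.5 equiv), −78 °C to rt; aq NaHCO3/MeOH work-up
Reagents that add atoms: chlorotrimethylsilane, C[Si](C)(C)Cl; trimethylsilyl trifluoromethanesulfonate, C[Si](C)(C)OS(=O)(=O)C(F)(F)F (N-silyl group of intermediates 8 to 10 only)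
Why: Directed ortho-metalation after in-flask N-silylation of the N–H should lithiate the ring carbon between the carbamate and an OMOM group (the two open ring positions are equivalent by symmetry), Me3SiCl traps the aryllithium, and the labile N–Si bond is hydrolysed on work-up.

Step 6
Reactants: 11 3,5-bis(methoxymethoxy)-4-(3-methylbut-2-en-1-yl)-2-(trimethylsilyl)phenyl N-(propan-2-yl)carbamate
Product: 13 3,5-bis(methoxymethoxy)-4-(3-methylbut-2-en-1-yl)-2-(trimethylsilyl)phenyl trifluoromethanesulfonate, via 2-silylphenol 12 (not isolated)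
Conditions: DBU (1.5 equiv), Et2NH (1.3 equiv), MeCN, 40 °C; then PhNTf2 (1.5 equiv), rt
Reagents that add atoms: N-phenylbis(trifluoromethanesulfonimide), O=S(=O)(N(c1ccccc1)S(=O)(=O)C(F)(F)F)C(F)(F)F
Why: E1cB cleavage of the N-monosubstituted carbamate by DBU should release isopropyl isocyanate (scavenged by Et2NH as a urea) and the phenoxide of 12, which is sulfonylated in the same pot to give the ortho-silylaryl triflate.

Step 7
Reactants: 14 3-bromo-4,5-dihydroxybenzaldehyde
Product: 15 3-bromo-4,5-bis(methoxymethoxy)benzaldehyde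
Conditions: MOMCl (2.5 equiv), K2CO3 (4 equiv), acetone, 0 °C to rt
Reagents that add atoms: chloromethyl methyl ether, COCCl
Why: O-Alkylation of both catechol hydroxyls under mild carbonate base should leave the aldehyde and the aryl bromide untouched.

Step 8
Reactants: 15 3-bromo-4,5-bis(methoxymethoxy)benzaldehyde
Product: 16 3,4-bis(methoxymethoxy)-5-(3-methylbut-2-en-1-yl)benzaldehyde
Conditions: tributyl(3-methylbut-2-en-1-yl)stannane (1.3 equiv), Pd(PPh3)4 (5 mol%), DMF, 95 °C
Reagents that add atoms: tributyl(3-methylbut-2-en-1-yl)stannane, CCCC[Sn](CCCC)(CCCC)CC=C(C)C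
Why: Stille cross-coupling (oxidative addition of zerovalent palladium into the aryl–Br bond, transmetalation of the allylstannane, reductive elimination at the less hindered primary allyl terminus) should give the linear prenyl arene without touching the aldehyde.

Step 9
Reactants: 16 3,4-bis(methoxymethoxy)-5-(3-methylbut-2-en-1-yl)benzaldehyde
Product: 17 ethyl 3-[3,4-bis(methoxymethoxy)-5-(3-methylbut-2-en-1-yl)phenyl]-3-oxopropanoate
Conditions: N2CHCO2Et (1.3 equiv), SnCl2 (20 mol%), CH2Cl2, rt
Reagents that add atoms: ethyl diazoacetate, CCOC(=O)C=[N+]=[N-]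
Why: Roskamp homologation, in which the diazo carbon adds to the SnCl2-activated aldehyde and a 1,2-hydride shift with loss of N2 follows, should give the β-keto ester in one operation.

Step 10
Reactants: 17 ethyl 3-[3,4-bis(methoxymethoxy)-5-(3-methylbut-2-en-1-yl)phenyl]-3-oxopropanoate
Product: 18 ethyl (3S)-3-[3,4-bis(methoxymethoxy)-5-(3-methylbut-2-en-1-yl)phenyl]-3-hydroxypropanoate
Conditions: RuCl(p-cymene)[(S,S)-TsDPEN] (1 mol%), HCO2H/Et3N (5:2), 30 °C
Reagents that add atoms: none
Why: Noyori asymmetric transfer hydrogenation delivers hydride from the Ru–H/N–H catalyst to one face of the aryl ketone through a six-membered transition state ordered by the aryl/arene CH–π contact, which with the (S,S)-ligand should give the (S)-carbinol (the future C2) by analogy with simple aryl ketones, while the isolated alkene is not reduced.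

Step 11
Reactants: 18 ethyl (3S)-3-[3,4-bis(methoxymethoxy)-5-(3-methylbut-2-en-1-yl)phenyl]-3-hydroxypropanoate
Product: 19 ethyl (3S)-3-[3,4-bis(methoxymethoxy)-5-(3-methylbut-2-en-1-yl)phenyl]-3-[(trimethylsilyl)oxy]propanoate
Conditions: Me3SiCl (1.3 equiv), imidazole (2 equiv), CH2Cl2, 0 °C; filtration through basic alumina
Reagents that add atoms: chlorotrimethylsilane, C[Si](C)(C)Cl
Why: O-Silylation of the secondary alcohol leaves C2 untouched and installs an O–SiMe3 bond that fluoride can open to a proton-free alkoxide in the next step.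

Step 12
Reactants: 13 3,5-bis(methoxymethoxy)-4-(3-methylbut-2-en-1-yl)-2-(trimethylsilyl)phenyl trifluoromethanesulfonate; 19 ethyl (3S)-3-[3,4-bis(methoxymethoxy)-5-(3-methylbut-2-en-1-yl)phenyl]-3-[(trimethylsilyl)oxy]propanoate
Product: 22 (2S)-2-[3,4-bis(methoxymethoxy)-5-(3-methylbut-2-en-1-yl)phenyl]-5,7-bis(methoxymethoxy)-6-(3-methylbut-2-en-1-yl)-2,3-dihydro-4H-chromen-4-one, via 3,5-bis(methoxymethoxy)-4-prenylbenzyne 20 (not isolated), via arylpotassium adduct 21 (not isolated)
Conditions: 13 (1.3 equiv, added over 1 h), KF (3 equiv), 18-crown-6 (3 equiv), THF (0.03 M), 0 °C to rt; pH 7 phosphate buffer quench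
Reagents that add atoms: none
Why: Proposed new method: fluoride removes the ring SiMe3 group of 13 so that triflate is expelled and aryne 20 forms, and the same fluoride opens the O–SiMe3 bond of 19 to an alkoxide that carries no O–H; the alkoxide oxygen adds to the aryne carbon that becomes C8a, and the resulting aryl anion 21 at C4a attacks the ester carbonyl, forming the C4–C4a bond and expelling ethoxide, which Me3SiF captures as EtOSiMe3 so that fluoride is returned and the medium stays only weakly basic. The closest known reaction types are the fluoride-induced annulation of arynes with salicylate esters to xanthones (O-addition, then intramolecular acyl capture by the aryl anion) and the O-arylation of aliphatic alcohols by arynes; what is new is an aliphatic β-silyloxy ester as the partner, giving a chroman-4-one. Ring C closes in the 6-exo-trig mode (aryl carbanion onto the exocyclic C=O). No stereocentre is created: C2 is the carbinol carbon of 19, none of its four bonds is touched, and its (S) configuration is therefore retained. The step needs regioselective addition to the aryne, secured by the OMOM group beside the triple bond (its σ-withdrawal and the resulting distortion place the negative charge on the adjacent carbon, so oxygen enters at the remote carbon, which is also the less hindered one, flanked by C8–H), and it needs acyl capture to outrun protonation, secured by the proton-free silyl ether and the six-membered transition state. Because the prenyl group lies para to the attacked carbon, only the 6-prenyl skeleton can result.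

Step 13
Reactants: 22 (2S)-2-[3,4-bis(methoxymethoxy)-5-(3-methylbut-2-en-1-yl)phenyl]-5,7-bis(methoxymethoxy)-6-(3-methylbut-2-en-1-yl)-2,3-dihydro-4H-chromen-4-one
Product: 23 (2S)-2-[3,4-dihydroxy-5-(3-methylbut-2-en-1-yl)phenyl]-5,7-dihydroxy-6-(3-methylbut-2-en-1-yl)-2,3-dihydro-4H-chromen-4-one (CNP0117506.1)
Conditions: 3 M aq HCl, MeOH (degassed), 45 °C, short reaction time
Reagents that add atoms: none
Why: Acid-catalysed acetal exchange with methanol should remove all four MOM groups as dimethoxymethane under dilute, brief conditions of the kind used for MOM ethers of prenylated flavanones, chosen to limit acid cyclisation of the prenyl groups onto neighbouring phenols and not to open ring C, so that C2 keeps its configuration.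

**Compound list**

1 | resorcinol | Oc1cccc(O)c1 | starting material
2 | 1,3-bis(methoxymethoxy)benzene | COCOc1cccc(OCOC)c1 | intermediate
3 | [2,6-bis(methoxymethoxy)phenyl]lithium | [Li]c1c(OCOC)cccc1OCOC | intermediate (not isolated)
4 | 1,3-bis(methoxymethoxy)-2-(3-methylbut-2-en-1-yl)benzene | COCOc1cccc(OCOC)c1CC=C(C)C | intermediate
5 | 2-[3,5-bis(methoxymethoxy)-4-(3-methylbut-2-en-1-yl)phenyl]-4,4,5,5-tetramethyl-1,3,2-dioxaborolane | COCOc1cc(B2OC(C)(C)C(C)(C)O2)cc(OCOC)c1CC=C(C)C | intermediate (not isolated)
6 | 3,5-bis(methoxymethoxy)-4-(3-methylbut-2-en-1-yl)phenol | COCOc1cc(O)cc(OCOC)c1CC=C(C)C | intermediate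
7 | 3,5-bis(methoxymethoxy)-4-(3-methylbut-2-en-1-yl)phenyl N-(propan-2-yl)carbamate | COCOc1cc(OC(=O)NC(C)C)cc(OCOC)c1CC=C(C)C | intermediate
8 | 3,5-bis(methoxymethoxy)-4-(3-methylbut-2-en-1-yl)phenyl N-(propan-2-yl)-N-(trimethylsilyl)carbamate | COCOc1cc(OC(=O)N(C(C)C)[Si](C)(C)C)cc(OCOC)c1CC=C(C)C | intermediate (not isolated)
9 | 2-lithio derivative of 8 (lithium on the ring carbon between the carbamate oxygen and an OMOM group) | COCOc1cc(OC(=O)N(C(C)C)[Si](C)(C)C)c([Li])c(OCOC)c1CC=C(C)C | intermediate (not isolated)
10 | 3,5-bis(methoxymethoxy)-4-(3-methylbut-2-en-1-yl)-2-(trimethylsilyl)phenyl N-(propan-2-yl)-N-(trimethylsilyl)carbamate | COCOc1cc(OC(=O)N(C(C)C)[Si](C)(C)C)c([Si](C)(C)C)c(OCOC)c1CC=C(C)C | intermediate (not isolated)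
11 | 3,5-bis(methoxymethoxy)-4-(3-methylbut-2-en-1-yl)-2-(trimethylsilyl)phenyl N-(propan-2-yl)carbamate | COCOc1cc(OC(=O)NC(C)C)c([Si](C)(C)C)c(OCOC)c1CC=C(C)C | intermediate
12 | 3,5-bis(methoxymethoxy)-4-(3-methylbut-2-en-1-yl)-2-(trimethylsilyl)phenol | COCOc1cc(O)c([Si](C)(C)C)c(OCOC)c1CC=C(C)C | intermediate (not isolated)
13 | 3,5-bis(methoxymethoxy)-4-(3-methylbut-2-en-1-yl)-2-(trimethylsilyl)phenyl trifluoromethanesulfonate | COCOc1cc(OS(=O)(=O)C(F)(F)F)c([Si](C)(C)C)c(OCOC)c1CC=C(C)C | intermediate
14 | 3-bromo-4,5-dihydroxybenzaldehyde | O=Cc1cc(O)c(O)c(Br)c1 | starting material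
15 | 3-bromo-4,5-bis(methoxymethoxy)benzaldehyde | O=Cc1cc(OCOC)c(OCOC)c(Br)c1 | intermediate
16 | 3,4-bis(methoxymethoxy)-5-(3-methylbut-2-en-1-yl)benzaldehyde | O=Cc1cc(OCOC)c(OCOC)c(CC=C(C)C)c1 | intermediate
17 | ethyl 3-[3,4-bis(methoxymethoxy)-5-(3-methylbut-2-en-1-yl)phenyl]-3-oxopropanoate | CCOC(=O)CC(=O)c1cc(OCOC)c(OCOC)c(CC=C(C)C)c1 | intermediate
18 | ethyl (3S)-3-[3,4-bis(methoxymethoxy)-5-(3-methylbut-2-en-1-yl)phenyl]-3-hydroxypropanoate | CCOC(=O)C[C@H](O)c1cc(OCOC)c(OCOC)c(CC=C(C)C)c1 | intermediate
19 | ethyl (3S)-3-[3,4-bis(methoxymethoxy)-5-(3-methylbut-2-en-1-yl)phenyl]-3-[(trimethylsilyl)oxy]propanoate | CCOC(=O)C[C@H](O[Si](C)(C)C)c1cc(OCOC)c(OCOC)c(CC=C(C)C)c1 | intermediate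
20 | 3,5-bis(methoxymethoxy)-4-(3-methylbut-2-en-1-yl)benzyne (1,2-didehydrobenzene, triple bond between the former C–OTf and C–Si carbons) | COCOC1=C(CC=C(C)C)C(OCOC)=CC#C1 | intermediate (not isolated)
21 | arylpotassium adduct: ethyl (3S)-3-aryl-3-aryloxypropanoate with potassium on the ring carbon between the new ether oxygen and an OMOM group | CCOC(=O)C[C@H](Oc1cc(OCOC)c(CC=C(C)C)c(OCOC)c1[K])c1cc(OCOC)c(OCOC)c(CC=C(C)C)c1 | intermediate (not isolated)
22 | (2S)-2-[3,4-bis(methoxymethoxy)-5-(3-methylbut-2-en-1-yl)phenyl]-5,7-bis(methoxymethoxy)-6-(3-methylbut-2-en-1-yl)-2,3-dihydro-4H-chromen-4-one | CC(C)=CCc1cc([C@@H]2CC(=O)c3c(cc(OCOC)c(CC=C(C)C)c3OCOC)O2)cc(OCOC)c1OCOC | intermediate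
23 | (2S)-2-[3,4-dihydroxy-5-(3-methylbut-2-en-1-yl)phenyl]-5,7-dihydroxy-6-(3-methylbut-2-en-1-yl)-2,3-dihydro-4H-chromen-4-one | CC(C)=CCc1cc([C@@H]2CC(=O)c3c(cc(O)c(CC=C(C)C)c3O)O2)cc(O)c1O | target

**Step count and risks**

Total steps: 13. Longest linear sequence: 8 steps (steps 1 to 6, then 12 and 13).

Steps most likely to fail:

Step 12 (Proposed new method). What may go wrong: the aryl anion may be protonated (by adventitious water, the crown ether or the C3 hydrogens) before it reaches the ester, stopping at the open aryl ether. The alkoxide released from 19 may undergo β-elimination or retro-aldol cleavage before it finds the aryne. Residual alkoxide may open ring C of 22 to the chalcone and so erode the configuration at C2. Fallback with known chemistry (Mitsunobu etherification, then Parham cycloacylation), setting out from phenol 6 and keto ester 17 and returning to the route at 22: 17 is reduced as in step 10 but with RuCl(p-cymene)[(R,R)-TsDPEN] to ethyl (3R)-3-[3,4-bis(methoxymethoxy)-5-(3-methylbut-2-en-1-yl)phenyl]-3-hydroxypropanoate F1. Phenol 6 is brominated at one of its two equivalent ortho positions (NBS, CH2Cl2, −78 °C) to 2-bromo-3,5-bis(methoxymethoxy)-4-(3-methylbut-2-en-1-yl)phenol F2. Mitsunobu coupling of F1 with F2 (PPh3, DIAD, toluene, 0 °C) should form the O1–C2 bond with inversion and give the (3S)-aryl ether bromo ester F3. Bromine–lithium exchange (t-BuLi, 2.1 equiv, THF, −100 °C) gives the aryllithium F4, which closes ring C onto the ester and gives 22.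

Step 3. What may go wrong: hydroboration or isomerisation of the prenyl double bond by the iridium boryl/HBpin system, or slow C–H activation of the electron-rich ring. Fallback that removes the alkene from the borylation by changing the order of events, setting out from 2 and returning at 6: 2 is borylated under the same catalyst at its only unflanked CH to the arylboronic pinacol ester F5 and oxidised (H2O2, aq NaOH) to 3,5-bis(methoxymethoxy)phenol F6. Silylation (i-Pr3SiCl, imidazole, DMF) gives the triisopropylsilyl ether F7, whose bulky, non-coordinating silyloxy group leaves the CH between the two OMOM groups as the lithiation site. n-BuLi/TMEDA gives the aryllithium F8 and prenyl bromide gives the prenylated silyl ether F9. Bu4NF in THF removes the silyl group and gives 6.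

Step 9. What may go wrong: slow addition of the diazo ester to the electron-rich aldehyde, aryl instead of hydride migration in the diazonium adduct, and Lewis-acid-induced loss of MOM groups. Fallback by addition and oxidation instead of diazo homologation, setting out from 16 and returning at 17: the lithium enolate of ethyl acetate (LiN(i-Pr)2, EtOAc, THF, −78 °C) adds to 16 to give the racemic ethyl 3-hydroxy ester F10, and Dess–Martin periodinane (NaHCO3, CH2Cl2, rt) oxidises it to 17.

**Further compounds**

F1 | step 12 | ethyl (3R)-3-[3,4-bis(methoxymethoxy)-5-(3-methylbut-2-en-1-yl)phenyl]-3-hydroxypropanoate | CCOC(=O)C[C@@H](O)c1cc(OCOC)c(OCOC)c(CC=C(C)C)c1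
F2 | step 12 | 2-bromo-3,5-bis(methoxymethoxy)-4-(3-methylbut-2-en-1-yl)phenol | COCOc1cc(O)c(Br)c(OCOC)c1CC=C(C)C
F3 | step 12 | ethyl (3S)-3-[3,4-bis(methoxymethoxy)-5-(3-methylbut-2-en-1-yl)phenyl]-3-[2-bromo-3,5-bis(methoxymethoxy)-4-(3-methylbut-2-en-1-yl)phenoxy]propanoate | CCOC(=O)C[C@H](Oc1cc(OCOC)c(CC=C(C)C)c(OCOC)c1Br)c1cc(OCOC)c(OCOC)c(CC=C(C)C)c1
F4 | step 12 | aryllithium from F3 (lithium in place of bromine) | CCOC(=O)C[C@H](Oc1cc(OCOC)c(CC=C(C)C)c(OCOC)c1[Li])c1cc(OCOC)c(OCOC)c(CC=C(C)C)c1
F5 | step 3 | 2-[3,5-bis(methoxymethoxy)phenyl]-4,4,5,5-tetramethyl-1,3,2-dioxaborolane | COCOc1cc(B2OC(C)(C)C(C)(C)O2)cc(OCOC)c1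
F6 | step 3 | 3,5-bis(methoxymethoxy)phenol | COCOc1cc(O)cc(OCOC)c1
F7 | step 3 | [3,5-bis(methoxymethoxy)phenoxy]tri(propan-2-yl)silane | COCOc1cc(O[Si](C(C)C)(C(C)C)C(C)C)cc(OCOC)c1
F8 | step 3 | {2,6-bis(methoxymethoxy)-4-[tri(propan-2-yl)silyloxy]phenyl}lithium | [Li]c1c(OCOC)cc(O[Si](C(C)C)(C(C)C)C(C)C)cc1OCOC
F9 | step 3 | [3,5-bis(methoxymethoxy)-4-(3-methylbut-2-en-1-yl)phenoxy]tri(propan-2-yl)silane | COCOc1cc(O[Si](C(C)C)(C(C)C)C(C)C)cc(OCOC)c1CC=C(C)C
F10 | step 9 | ethyl 3-[3,4-bis(methoxymethoxy)-5-(3-methylbut-2-en-1-yl)phenyl]-3-hydroxypropanoate (racemic) | CCOC(=O)CC(O)c1cc(OCOC)c(OCOC)c(CC=C(C)C)c1
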